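A direct plan would build the side chain stepwise on the intact coumarin. The 7-O-prenyl ether A1 would be hydroxylated at its E-methyl group with SeO2 (A2), epoxidised with a titanium tartrate (A3), extended by two carbons to the β,γ-epoxy aldehyde A4 (sulfonate, vinyl cuprate, oxidative alkene cleavage) and finished by a chromium-mediated asymmetric 2-methylprop-1-enyl addition. Its weakest steps would be:
(a) the extension A3 → A4, which would spend three steps on one CH2CHO unit, through a sulfonate beside a fully substituted oxirane carbon, with cuprate and osmium reagents facing the coumarin enoate;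
(b) the final alkenyl addition, which would set C5' last, by reagent control alone, on an aldehyde prone to β-elimination with oxirane opening, on the most precious material;
(c) the allylic C–H hydroxylation A1 → A2, which over-oxidises to the enal and would have to be stopped early.

**Plan of the new route**

Locants: C1' is the OCH2 carbon, C2' and C3' are the oxirane carbons (C3' bears CH3), C5' is the carbinol carbon; ring A is the benzene ring, ring B the pyranone, ring C the oxirane.
The retrosynthesis cuts, in this order, the aryl ether bond O7–C1', the two C–O bonds of ring C (back to an E-C2'=C3' primary allylic alcohol) and the C4'–C5' bond.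
The feature that allows the last cut: the C5' hydroxyl stands 1,5 to the C1' oxygen across C2'–C3'(CH3), and ring C is a masked E-alkene. The chain is therefore the retron of a δ-hydroxy-β-methyl enoate, that is, of a vinylogous aldol between two C5 units of the same origin (ethyl 3-methylbut-2-enoate and 3-methylbut-2-enal).
Ring C arises first, on a coumarin-free C10 chain in which C5' (aldol catalyst) and C2'/C3' (tartrate) are each set by a catalyst on small material; rings A and B enter whole only in step 6.
No allylic C–H oxidation, no two-carbon extension and no late carbonyl addition occur.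

Key step: step 2

Assumption: 7-hydroxy-8-methoxycoumarin (10) is purchasable, and the (R,R)-bisphosphoramide is taken to attack the Re face of 3-methylbut-2-enal as with other conjugated aldehydes; the (S,S)-antipode would be used if the sense proved opposite.

**Route**

Step 1
Reactants: 1 ethyl 3-methylbut-2-enoate
Product: 3 tert-butyl[(1-ethoxy-3-methylbuta-1,3-dien-1-yl)oxy]dimethylsilane, via lithium dienolate 2 (not isolated)
Conditions: LiN(iPr)2 (1.1 equiv), THF, −78 °C; then TBSCl, DMPU, −78 °C → rt; pentane filtration, distillation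
Reagents that add atoms: tert-butyl(chloro)dimethylsilane, CC(C)(C)[Si](C)(C)Cl
Why: Kinetic γ-deprotonation of the β,β-dimethyl enoate gives the extended lithium dienolate 2, which the silyl chloride traps on oxygen (silyl ketene acetal formation); the ketene acetal geometry is of no consequence because only the terminal CH2 reacts later.

Step 2
Reactants: 3 tert-butyl[(1-ethoxy-3-methylbuta-1,3-dien-1-yl)oxy]dimethylsilane; 4 3-methylbut-2-enal
Product: 6 ethyl (2E,5R)-5-hydroxy-3,7-dimethylocta-2,6-dienoate, via trichlorosilyl ether 5 (not isolated)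
Conditions: SiCl4 (1.1 equiv), (R,R)-N,N'-bis[4-(3,5-dihydro-3,5-dimethyl-4H-dinaphtho[2,1-d:1',2'-f][1,3,2]diazaphosphepin-4-oxide)]-N,N'-dimethylpentane-1,5-diamine (C51H52N6O2P2, 2 mol %), i-Pr2NEt (5 mol %), CH2Cl2, −78 °C; cold sat. aq. NaHCO3
Reagents that add atoms: none
Why: The bisphosphoramide binds SiCl4 and ionises a chloride to give a chiral trichlorosilyl cation that activates the aldehyde; 3 attacks the bound carbonyl through an open transition state with its unsubstituted γ-CH2 terminus, chloride takes the TBS group, and the trichlorosilyl aldolate 5 is hydrolysed on work-up. The closest known reaction type is the Lewis-base-activated SiCl4 catalytic enantioselective vinylogous Mukaiyama aldol addition of ester-derived silyl dienol ethers to conjugated aldehydes. No ring is closed; the step forms the C4'–C5' bond and turns the dienol ether into the E-C2'=C3' enoate, the E geometry following from reaction through the s-trans dienol ether (C4' anti to the ester carbon). C5' is set by the catalyst alone, attack on the Re face of the aldehyde giving the R carbinol. The step needs γ over α regioselectivity, 1,2 over 1,4 addition and enantioface control: the first should be secured by the bulk of the catalyst-bound silicon cation against the substituted α-carbon, the second by the two β-methyl groups of 4, the third by the binaphthyldiamine units around silicon.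

Step 3
Reactants: 6 ethyl (2E,5R)-5-hydroxy-3,7-dimethylocta-2,6-dienoate
Product: 7 ethyl (2E,5R)-5-[(tert-butyldimethylsilyl)oxy]-3,7-dimethylocta-2,6-dienoate
Conditions: TBSCl (1.3 equiv), imidazole (2.5 equiv), DMF, rt
Reagents that add atoms: tert-butyl(chloro)dimethylsilane, CC(C)(C)[Si](C)(C)Cl
Why: Imidazole-mediated silylation masks the C5' hydroxyl, which would otherwise be a second allylic alcohol (and the fast-reacting antipode for the D-tartrate) in the titanium-tartrate epoxidation of step 5; no stereocentre is touched.

Step 4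
Reactants: 7 ethyl (2E,5R)-5-[(tert-butyldimethylsilyl)oxy]-3,7-dimethylocta-2,6-dienoate
Product: 8 (2E,5R)-5-[(tert-butyldimethylsilyl)oxy]-3,7-dimethylocta-2,6-dien-1-ol
Conditions: i-Bu2AlH (2.3 equiv), CH2Cl2, −78 °C; aq. potassium sodium tartrate
Reagents that add atoms: none
Why: Two hydride transfers from i-Bu2AlH at −78 °C should reduce the enoate 1,2 to the E allylic alcohol (ester-to-alcohol reduction) without touching the silyl ether or the alkene geometry.

Step 5
Reactants: 8 (2E,5R)-5-[(tert-butyldimethylsilyl)oxy]-3,7-dimethylocta-2,6-dien-1-ol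
Product: 9 [(2R,3R)-3-{(2R)-2-[(tert-butyldimethylsilyl)oxy]-4-methylpent-3-en-1-yl}-3-methyloxiran-2-yl]methanol
Conditions: Ti(OiPr)4 (10 mol %), D-(−)-diisopropyl tartrate (12 mol %), t-BuOOH (1.5 equiv, in decane), 4 Å MS, CH2Cl2, −20 °C; cold aq. NaOH/brine work-up
Reagents that add atoms: tert-butyl hydroperoxide, CC(C)(C)OO
Why: Sharpless asymmetric epoxidation: the primary alkoxide of 8 and the peroxide bind to the dimeric titanium tartrate and oxygen is passed to one face of the C2'=C3' alkene in a concerted transfer, the D-(−)-tartrate giving the 2'R,3'R oxirane (the L-(+)-ester gives 2S,3S with geraniol-type E-3-methylalk-2-enols), the trans relation of C1' and C4' coming from the E alkene and the C6'=C7' alkene staying untouched because it has no free allylic hydroxyl.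

Step 6
Reactants: 9 [(2R,3R)-3-{(2R)-2-[(tert-butyldimethylsilyl)oxy]-4-methylpent-3-en-1-yl}-3-methyloxiran-2-yl]methanol; 10 7-hydroxy-8-methoxycoumarin
Product: 11 7-{[(2R,3R)-3-{(2R)-2-[(tert-butyldimethylsilyl)oxy]-4-methylpent-3-en-1-yl}-3-methyloxiran-2-yl]methoxy}-8-methoxycoumarin
Conditions: PPh3 (1.3 equiv), diisopropyl azodicarboxylate (1.3 equiv), THF, 0 °C → rt
Reagents that add atoms: none
Why: Mitsunobu etherification: the phosphine–azodicarboxylate adduct is protonated by the acidic phenol, the primary C1' hydroxyl becomes an oxyphosphonium ion and is displaced by the phenoxide in an SN2 step at the CH2 carbon, so that no free alkoxide arises that could migrate the oxirane (Payne rearrangement) and C2', C3' and C5' are untouched.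

Step 7
Reactants: 11 7-{[(2R,3R)-3-{(2R)-2-[(tert-butyldimethylsilyl)oxy]-4-methylpent-3-en-1-yl}-3-methyloxiran-2-yl]methoxy}-8-methoxycoumarin
Product: 12 7-{[(2R,3R)-3-[(2R)-2-hydroxy-4-methylpent-3-en-1-yl]-3-methyloxiran-2-yl]methoxy}-8-methoxycoumarin
Conditions: Bu4NF (1.5 equiv), AcOH (1.5 equiv), THF, 0 °C → rt; pH 7 buffer work-up
Reagents that add atoms: none
Why: Fluoride cleaves the Si–O bond (desilylation) while acetic acid keeps the medium near neutral, so that the freed C5' hydroxyl should not open the oxirane and the lactone, the trisubstituted oxirane and the allylic alcohol should survive.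

**Compound list**

1 | ethyl 3-methylbut-2-enoate | CCOC(=O)C=C(C)C | starting material
2 | lithium 1-ethoxy-3-methylbuta-1,3-dien-1-olate (either enolate geometry) | CCOC(O[Li])=CC(C)=C | intermediate
3 | tert-butyl[(1-ethoxy-3-methylbuta-1,3-dien-1-yl)oxy]dimethylsilane (either ketene acetal geometry) | CCOC(O[Si](C)(C)C(C)(C)C)=CC(C)=C | intermediate
4 | 3-methylbut-2-enal | CC(C)=CC=O | starting material
5 | ethyl (2E,5R)-3,7-dimethyl-5-[(trichlorosilyl)oxy]octa-2,6-dienoate | CCOC(=O)/C=C(\C)C[C@@H](O[Si](Cl)(Cl)Cl)C=C(C)C | intermediate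
6 | ethyl (2E,5R)-5-hydroxy-3,7-dimethylocta-2,6-dienoate | CCOC(=O)/C=C(\C)C[C@@H](O)C=C(C)C | intermediate
7 | ethyl (2E,5R)-5-[(tert-butyldimethylsilyl)oxy]-3,7-dimethylocta-2,6-dienoate | CCOC(=O)/C=C(\C)C[C@@H](O[Si](C)(C)C(C)(C)C)C=C(C)C | intermediate
8 | (2E,5R)-5-[(tert-butyldimethylsilyl)oxy]-3,7-dimethylocta-2,6-dien-1-ol | OC/C=C(\C)C[C@@H](O[Si](C)(C)C(C)(C)C)C=C(C)C | intermediate
9 | [(2R,3R)-3-{(2R)-2-[(tert-butyldimethylsilyl)oxy]-4-methylpent-3-en-1-yl}-3-methyloxiran-2-yl]methanol | OC[C@H]1O[C@]1(C)C[C@@H](O[Si](C)(C)C(C)(C)C)C=C(C)C | intermediate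
10 | 7-hydroxy-8-methoxy-2H-chromen-2-one (7-hydroxy-8-methoxycoumarin) | COc1c(O)ccc2ccc(=O)oc12 | starting material
11 | 7-{[(2R,3R)-3-{(2R)-2-[(tert-butyldimethylsilyl)oxy]-4-methylpent-3-en-1-yl}-3-methyloxiran-2-yl]methoxy}-8-methoxy-2H-chromen-2-one | COc1c(OC[C@H]2O[C@]2(C)C[C@@H](O[Si](C)(C)C(C)(C)C)C=C(C)C)ccc2ccc(=O)oc12 | intermediate
12 | 7-{[(2R,3R)-3-[(2R)-2-hydroxy-4-methylpent-3-en-1-yl]-3-methyloxiran-2-yl]methoxy}-8-methoxy-2H-chromen-2-one | COc1c(OC[C@H]2O[C@]2(C)C[C@@H](O)C=C(C)C)ccc2ccc(=O)oc12 | target

**Count and risks**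

Total steps: 7. Longest linear sequence: 7 steps (1 → 12); the coumarin 10 enters in step 6.

Steps most likely to fail:

1. Step 2. Enantiofacial or E/Z control may erode with the β,β-disubstituted enal (a Z adduct would lactonise), or the allylic trichlorosilyl aldolate may ionise before work-up. Fallback, setting out from 4 and returning at 8: asymmetric propargylboration of 4 with B-allenyldiisopinocampheylborane (the antipode chosen that attacks the Re face; Et2O, −78 °C; NaOH/H2O2 work-up) would give (4R)-6-methylhept-5-en-1-yn-4-ol F1. Silylation (TBSCl, imidazole, DMF) would give tert-butyldimethyl{[(4R)-6-methylhept-5-en-1-yn-4-yl]oxy}silane F2. Zirconium-catalysed methylalumination of the terminal alkyne (Me3Al, Cp2ZrCl2 20 mol %, CH2Cl2; Negishi carboalumination), then n-BuLi and paraformaldehyde, would add CH3 at C3' and C1' at C2' syn across the triple bond, which fixes the E geometry and gives 8.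

2. Step 6. The activated phosphorus species or the phenoxide may attack the oxirane instead of C1', or activation of the carbinol beside the trisubstituted oxirane may be slow with the ortho-substituted phenol. Fallback, setting out from 9 and returning at 11: sulfonylation (3-nitrobenzenesulfonyl chloride, Et3N, DMAP cat., CH2Cl2, −20 °C) would give [(2R,3R)-3-{(2R)-2-[(tert-butyldimethylsilyl)oxy]-4-methylpent-3-en-1-yl}-3-methyloxiran-2-yl]methyl 3-nitrobenzenesulfonate F3. Direct SN2 displacement at C1' by the caesium phenoxide of 10 (Cs2CO3, DMF, rt) would then give 11.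

3. Step 7. After loss of silicon the C5' oxygen may open the oxirane at C2', or basic fluoride may open the lactone. Fallback, setting out from 6 and returning at 12, with no silyl ether made at all: i-Bu2AlH reduction of 6 would give (2E,5R)-3,7-dimethylocta-2,6-diene-1,5-diol F4. Titanium–D-(−)-diisopropyl tartrate epoxidation with 1.0 equiv t-BuOOH at −25 °C, stopped short of full conversion, would give (2R)-1-[(2R,3R)-3-(hydroxymethyl)-2-methyloxiran-2-yl]-4-methylpent-3-en-2-ol F5; the primary E-allylic alcohol should react much faster than the secondary one, whose alkene carries a cis methyl group. Mitsunobu etherification of F5 with 10 at the primary carbinol would give 12 directly.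

**Further compounds**

F1 | step 2 | (4R)-6-methylhept-5-en-1-yn-4-ol | C#CC[C@@H](O)C=C(C)C
F2 | step 2 | tert-butyldimethyl{[(4R)-6-methylhept-5-en-1-yn-4-yl]oxy}silane | C#CC[C@@H](O[Si](C)(C)C(C)(C)C)C=C(C)C
F3 | step 6 | [(2R,3R)-3-{(2R)-2-[(tert-butyldimethylsilyl)oxy]-4-methylpent-3-en-1-yl}-3-methyloxiran-2-yl]methyl 3-nitrobenzenesulfonate | O=S(=O)(OC[C@H]1O[C@]1(C)C[C@@H](O[Si](C)(C)C(C)(C)C)C=C(C)C)c1cccc([N+](=O)[O-])c1
F4 | step 7 | (2E,5R)-3,7-dimethylocta-2,6-diene-1,5-diol | OC/C=C(\C)C[C@@H](O)C=C(C)C
F5 | step 7 | (2R)-1-[(2R,3R)-3-(hydroxymethyl)-2-methyloxiran-2-yl]-4-methylpent-3-en-2-ol | OC[C@H]1O[C@]1(C)C[C@@H](O)C=C(C)C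
A1 | direct plan | 8-methoxy-7-[(3-methylbut-2-en-1-yl)oxy]-2H-chromen-2-one | COc1c(OCC=C(C)C)ccc2ccc(=O)oc12
A2 | direct plan | 7-{[(2E)-4-hydroxy-3-methylbut-2-en-1-yl]oxy}-8-methoxy-2H-chromen-2-one | COc1c(OC/C=C(\C)CO)ccc2ccc(=O)oc12
A3 | direct plan | 7-{[(2R,3R)-3-(hydroxymethyl)-3-methyloxiran-2-yl]methoxy}-8-methoxy-2H-chromen-2-one | COc1c(OC[C@H]2O[C@]2(C)CO)ccc2ccc(=O)oc12
A4 | direct plan | 2-[(2R,3R)-3-{[(8-methoxy-2-oxo-2H-chromen-7-yl)oxy]methyl}-2-methyloxiran-2-yl]acetaldehyde | COc1c(OC[C@H]2O[C@]2(C)CC=O)ccc2ccc(=O)oc12
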